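If the tris adduct in the flask has stood still since 50.0 min, the examiner's question is whether coupling partner remains to move it.

| flask | starting material | coupling partner | temperature | remark | time |
|---|---|---|---|---|---|
| green | 0.042 M | 0.063 M | 0 °C | the very flask that is asked about, followed so far |  |
| violet | 0.084 M | 0.063 M | −15 °C | run made earlier |  |
| flask | 0.042 M | 0.0630 M | 0 °C |  | 6.0 h |

- green (time / min: tris adduct / %, starting material / %): 20.0: 13, 3; 50.0: 18, 3; 90.0: 17, 0; 150: 18, 0; 240: 19, 3
- violet (time / min: tris adduct / %, starting material / %): 3.00: 0, 5; 6.00: 1, 2; 10.0: 1, 2; 12.0: 5, 4; 15.0: 5, 0

(each reading ± 2 percentage points)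

- Friday's: change nothing and wait 3.0 h more
- Tuesday's: at 6.0 h take out 90% of the tris adduct then present, then wait 3.0 h
- Saturday's: at 6.0 h raise the temperature by 20 K, then wait 3.0 h
- Wednesday's: at 6.0 h add coupling partner, 100% of the amount charged, then wait 3.0 h

1. tris adduct, in percent of the starting material first charged, at 6.0 h
2. the option that brings most further tris adduct ("none" if no option brings more than 2 percentage points) (Friday's / Tuesday's / Saturday's / Wednesday's / none)
3. tris adduct present, with what was taken out counted in, in percent of the starting material first charged, after Friday's
4. tris adduct present, with what was taken out counted in, in percent of the starting material first charged, after Tuesday's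

- removed tris adduct is counted in
- additions bring no volume worth counting

**Where does the flask stand at 6.0 h?** The four green readings from 50.0 min on average 18.0% tris adduct, which I call y; with a reading error of 2 percentage points, they show no rise, so I commit to that value.

**What has that tris adduct cost in partner?** Each tris adduct holds 3 partners. With cA and cB the charges of starting material and coupling partner, the share of the partner charge not bound in tris adduct is one minus 3·y·cA/cB, which is 64.0%; call it the partner outside tris adduct, F.

**Weak spot: is partner still the limiting reagent?** The charges do not say. Spread over the 82.0% of the starting material that is not in tris adduct, F comes to 1.17 partners per molecule, and stalled intermediates could hold that.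

**Then what speaks against them?** The violet run does. One partner per molecule could take 75.0% of its starting material, yet its readings average 2.60% left, so by these readings about 22 points went without partner.

**Your answer?** I assume that route also runs in the green flask, which leaves partner unbound. I expect tris adduct to stay at y after Friday's and Tuesday's, and I answer none.

The forecast gives 18% (16% to 20.5%), 18.5% and 18.5%, and chooses Wednesday's: “partner exhaustion is the likely cause”. We part on the option.

The flask gives 17.1% at 6.0 h, 17.1% after Friday's and 17.1% after Tuesday's; the best option is none, and Wednesday's gains 0 points.

    starting material + coupling partner → mono adduct (k = 0.110 L mol⁻¹ s⁻¹, Ea = 57.0 kJ mol⁻¹)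
    coupling partner + mono adduct → bis adduct (k = 0.130 L mol⁻¹ s⁻¹, Ea = 37.0 kJ mol⁻¹)
    coupling partner + bis adduct → tris adduct (k = 0.330 L mol⁻¹ s⁻¹, Ea = 51.0 kJ mol⁻¹)
    coupling partner → decomposition product (k = 2.10 × 10⁻⁵ s⁻¹, Ea = 95.0 kJ mol⁻¹)
    2 starting material → homo dimer (k = 1.30 L mol⁻¹ s⁻¹, Ea = 45.0 kJ mol⁻¹)
    (constants at 0 °C)

In the flask, F from the result is 65.8%, made up of 41.7% of the partner charge still unbound at 360 min and 24.1% turned into decomposition product, while homo dimer holds 82.9% of the starting material. The neighbouring flask, with 0.017 M starting material, gives 30.5% tris adduct and 69.5% homo dimer. Its F is 75.3%, made up of 27.5% turned into decomposition product and 48% still unbound.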